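Birch takes its portions of J in quick succession, while its neighbour oak waits 4.0 min between them, so we ask whether the slower hand changes the E we collect.

| setting | birch | cedar | alder | oak |
|---|---|---|---|---|
| J | 2.0 M (in portions, 4) | 2.0 M (in portions, 4) | 2.0 M (in portions, 4) | 2.0 M (in portions, 4) |
| D | 1.00 M | 1.00 M | 1.00 M | 1.00 M |
| time | 4.0 h | 4.0 h | 4.0 h | 4.0 h |
| remark | the portions of J follow each other after 0.15 min, the first at the start | the portions of J follow each other after 0.40 min, the first at the start | the portions of J follow each other after 1.2 min, the first at the start | the portions of J follow each other after 4.0 min, the first at the start |

    J → E (k1 = 8.7 × 10⁻⁵ s⁻¹)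
    J + D → J.D (k2 = 0.0014 L mol⁻¹ s⁻¹)
    J → L (k3 = 6.1 × 10⁻⁵ s⁻¹)

1. amount of E at the end, in percent of the J charged for birch, cedar, alder, oak, in this order
2. the shape of the row from first to last (rises, then falls / falls, then rises / falls all the way / rises all the way / hardly changes)

We count in fractions of the J charged, and we first draw the curve for J all in at once. E sets off with a slope of 0.31 h⁻¹. D can bind half of the charge, so D is the limiting reagent. It falls within a few pairing times of 5.95 min, far shorter than J's own life of 1.88 h.

While D falls, J stands above the half that will outlive D, by half of D's remaining fraction. Added up over the fall, that surplus comes to ln(2) pairing times. The remaining half therefore runs as if it had started 8.25 min early. This is the knee, and beyond it J simply decays. E takes 0.588 of what decays, its selectivity share against L.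

By our reckoning J stands at 5.52 % at the end, which puts E at 26.15 %, on its way to a level of 29.4 %.

Now the portions. The average portion arrives 1.50 intervals after the start, so it misses some of J's decay. For oak this comes to 0.0533 turnovers: the lateness, meaning J's decay rate times that average delay. The J left at the end grows by the factor exp(lateness), and E loses the share of that extra J it would have received. For oak this is 0.17 percentage points, giving 25.98 %. The row should therefore hardly change.

The forecast reads 26.24 %, 26.23 %, 26.19 % and 26.05 %, and calls the shape "hardly changes", on the ground that “Dosing only delays the same trajectory”. Its numbers stand slightly above ours, and the two agree on the shape.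

The simulation gives 26.2 %, 26.2 %, 26.2 % and 26.1 %: the row hardly changes.

Slow addition makes no difference to E in oak or in birch, but lateness does show in the J left. Birch reads 5.37 % with a lateness of 0.00200. Oak's 0.0533 then gives 5.65 % against a reading of 5.70 %, and alder's 0.0160 gives 5.45 % against 5.45 %. Taking the path from J + D to J.D away lifts E in birch from 26.2 % to 51.8 %, which recovers 35 % of the E that is missing.

All constants were drawn at random within sensible limits; no experiment stands behind them.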